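The strategy opens pyranone ring C of half 2 (the 7-methoxy-4'-hydroxyflavone) at O1''–C2'', C3''–C4'' and C4''–C4a'' into a phenol oxygen, an arylacetylene and carbon monoxide. One palladium-catalysed carbonylative annulation makes these three bonds and closes that ring on a finished C8–C6'' biaryl. The precursor is 5,7-di-O-benzylacacetin carrying a 4-hydroxy-3-iodo-2,6-dimethoxyphenyl group at C8. The feature exploited is the local twofold symmetry of the future ring A of half 2. In the 4-aryl-3,5-dimethoxyphenol both carbons ortho to the hydroxyl are equivalent, so iodination, and thus C4a'', can only lead to the 6''-linked flavone. The C5'' and C7'' methoxy groups are told apart at the end by chelation to O4''.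

Key step: step 8

Locants: half 1 is the acacetin unit (unprimed, ring B primed). Half 2 is the second flavone (double-primed, ring B triple-primed).

Assumption: the target SMILES fixes no configuration at the hindered C8–C6'' axis, so compounds 12 and 15–19 are taken as racemic atropisomers.

Step 1
Reactants: 1 acacetin
Product: 3 5,7-bis(benzyloxy)-2-(4-methoxyphenyl)chromen-4-one, via 7-O-benzylacacetin 2 (not isolated)
Conditions: BnBr (3 equiv), K2CO3 (4 equiv), DMF, 80 °C
Reagents that add atoms: benzyl bromide, BrCc1ccccc1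
Why: Williamson etherification, in which the acidic 7-OH reacts first and the hydrogen-bonded 5-OH follows with excess bromide and heat; capping O5 is what later steers electrophiles from C6 to C8.

Step 2
Reactants: 3 5,7-bis(benzyloxy)-2-(4-methoxyphenyl)chromen-4-one
Product: 4 5,7-bis(benzyloxy)-8-iodo-2-(4-methoxyphenyl)chromen-4-one
Conditions: NIS (1.1 equiv), TFA (cat.), MeCN/CH2Cl2, 0 °C to rt, dark
Reagents that add atoms: N-iodosuccinimide, O=C1CCC(=O)N1I
Why: Electrophilic aromatic iodination, for which C8 is the most nucleophilic carbon of a 5,7-dialkoxyflavone and is flanked by only one benzyloxy group (C6 lies between two), while ring B and C3 are deactivated by the pyranone.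

Step 3
Reactants: 5 3,5-dimethoxyphenol
Product: 6 (3,5-dimethoxyphenoxy)triisopropylsilane
Conditions: TIPSCl, imidazole, DMF, rt
Reagents that add atoms: chlorotriisopropylsilane, CC(C)[Si](Cl)(C(C)C)C(C)C
Why: Standard phenol silylation; the bulky, weakly coordinating OTIPS group should survive nBuLi and aqueous base and should not compete as a directing group in step 4.

Step 4
Reactants: 6 (3,5-dimethoxyphenoxy)triisopropylsilane
Product: 9 [2,6-dimethoxy-4-(triisopropylsilyloxy)phenyl]boronic acid, via aryllithium 7 (not isolated), via lithium aryl(triisopropoxy)borate 8 (not isolated)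
Conditions: nBuLi, THF, 0 °C to rt; B(OiPr)3, −78 °C to rt; 1 M HCl to pH 5, 0 °C
Reagents that add atoms: triisopropyl borate, CC(C)OB(OC(C)C)OC(C)C; water, O
Why: Directed ortho-metalation, in which the two methoxy groups cooperate to place lithium on the carbon between them (the shielded silyloxy oxygen is a poor director), followed by borate trapping and mild hydrolysis.

Step 5
Reactants: 4 5,7-bis(benzyloxy)-8-iodo-2-(4-methoxyphenyl)chromen-4-one; 9 [2,6-dimethoxy-4-(triisopropylsilyloxy)phenyl]boronic acid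
Product: 10 5,7-bis(benzyloxy)-8-[2,6-dimethoxy-4-(triisopropylsilyloxy)phenyl]-2-(4-methoxyphenyl)chromen-4-one
Conditions: Pd(OAc)2 (5 mol %), SPhos (10 mol %), K3PO4, 9 (1.8 equiv), toluene/H2O, 100 °C
Reagents that add atoms: none
Why: Suzuki–Miyaura coupling with a bulky dialkylbiarylphosphine, the ligand class established for tetra-ortho-substituted biaryls; all four ortho groups are small oxygen substituents, excess 9 offsets protodeboronation, and any silyl loss only anticipates step 6.

Step 6
Reactants: 10 5,7-bis(benzyloxy)-8-[2,6-dimethoxy-4-(triisopropylsilyloxy)phenyl]-2-(4-methoxyphenyl)chromen-4-one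
Product: 11 5,7-bis(benzyloxy)-8-(4-hydroxy-2,6-dimethoxyphenyl)-2-(4-methoxyphenyl)chromen-4-one
Conditions: TBAF, AcOH, THF, 0 °C
Reagents that add atoms: none
Why: Fluoride-driven Si–O cleavage buffered with acetic acid, to which benzyl ethers, methyl ethers and the pyranone are inert.

Step 7
Reactants: 11 5,7-bis(benzyloxy)-8-(4-hydroxy-2,6-dimethoxyphenyl)-2-(4-methoxyphenyl)chromen-4-one
Product: 12 5,7-bis(benzyloxy)-8-(4-hydroxy-3-iodo-2,6-dimethoxyphenyl)-2-(4-methoxyphenyl)chromen-4-one
Conditions: NIS (1.0 equiv, slow addition), MeCN/CH2Cl2, −20 °C to 0 °C, dark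
Reagents that add atoms: N-iodosuccinimide, O=C1CCC(=O)N1I
Why: Electrophilic iodination of a free phloroglucinol-type phenol, far more reactive than the carbonyl-deactivated C6 of half 1 (which needed acid activation in step 2); the para carbon is blocked and the two ortho carbons are equivalent, so one equivalent of NIS should give a single monoiodide.

Step 8
Reactants: 12 5,7-bis(benzyloxy)-8-(4-hydroxy-3-iodo-2,6-dimethoxyphenyl)-2-(4-methoxyphenyl)chromen-4-one; 13 carbon monoxide; 14 1-(benzyloxy)-4-ethynylbenzene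
Product: 17 5,7-bis(benzyloxy)-8-[2-(4-benzyloxyphenyl)-5,7-dimethoxy-4-oxochromen-6-yl]-2-(4-methoxyphenyl)chromen-4-one (protected biflavone), via hydroxyaryl ynone 15 (not isolated), via diethylamino enone 16 (not isolated)
Conditions: PdCl2(dppf) (5 mol %), CO (20 bar), 14 (1.5 equiv), Et2NH/DMF, 100 °C, autoclave, no copper salt
Reagents that add atoms: none
Why: PdCl2(dppf) is reduced in situ to zerovalent palladium, which inserts into the C–I bond of 12; CO insertion gives the aroylpalladium iodide, and the amine-deprotonated alkyne 14 is transferred to it and reductively eliminated as ynone 15, forming C4a''–C4'' and C4''–C3''. Diethylamine adds to the ynone to give enaminone 16, whose C2'' is attacked by the neighbouring phenol oxygen with loss of the amine, a 6-endo addition–elimination that forms O1''–C2'' and closes ring C of half 2. The closest known reaction type is the palladium-catalysed carbonylative annulation of 2-iodophenols with terminal arylacetylenes and CO in a secondary amine, which gives flavones. No stereocentre is formed and the C8–C6'' axis remains racemic. The step needs flavone over aurone closure, secured by the enaminone because it removes the triple bond that a 5-exo attack would need; carbonylative over direct alkynylation, secured by CO pressure and the absence of copper; and a single site of ring fusion, secured by the iodine placed on the symmetric phenol ring. The flanking OH and OMe slow oxidative addition, which the weak C–I bond and 100 °C should offset, while the benzyl and methyl ethers and the pyranone of half 1 (only O1 could reclose after any reversible amine addition) are spectators.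

Step 9
Reactants: 17 protected biflavone
Product: 19 5,7-dihydroxy-8-[5-hydroxy-2-(4-hydroxyphenyl)-7-methoxy-4-oxochromen-6-yl]-2-(4-methoxyphenyl)chromen-4-one (target CNP0253922.0), via tetrakis(dichloroboryl) aryloxide 18 (not isolated)
Conditions: BCl3 (10 equiv), C6HMe5 (10 equiv), CH2Cl2, −78 °C to 0 °C; aqueous work-up
Reagents that add atoms: none
Why: Lewis-acid ether cleavage, in which BCl3 with pentamethylbenzene as a non-basic benzyl cation trap removes aryl benzyl ethers cold without C-benzylation and boron chelated between O4'' and O5'' activates only the peri methoxy group; the unchelated C7''-OMe and C4'-OMe resist BCl3 at or below 0 °C, and no hot protic acid is present to trigger Wessely–Moser isomerisation.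

Compound list
1 | acacetin, 5,7-dihydroxy-2-(4-methoxyphenyl)chromen-4-one | COc1ccc(-c2cc(=O)c3c(O)cc(O)cc3o2)cc1 | starting material
2 | 7-(benzyloxy)-5-hydroxy-2-(4-methoxyphenyl)chromen-4-one | COc1ccc(-c2cc(=O)c3c(O)cc(OCc4ccccc4)cc3o2)cc1 | intermediate (not isolated)
3 | 5,7-bis(benzyloxy)-2-(4-methoxyphenyl)chromen-4-one | COc1ccc(-c2cc(=O)c3c(OCc4ccccc4)cc(OCc4ccccc4)cc3o2)cc1 | intermediate
4 | 5,7-bis(benzyloxy)-8-iodo-2-(4-methoxyphenyl)chromen-4-one | COc1ccc(-c2cc(=O)c3c(OCc4ccccc4)cc(OCc4ccccc4)c(I)c3o2)cc1 | intermediate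
5 | 3,5-dimethoxyphenol | COc1cc(O)cc(OC)c1 | starting material
6 | (3,5-dimethoxyphenoxy)triisopropylsilane | COc1cc(O[Si](C(C)C)(C(C)C)C(C)C)cc(OC)c1 | intermediate
7 | [2,6-dimethoxy-4-(triisopropylsilyloxy)phenyl]lithium | [Li]c1c(OC)cc(O[Si](C(C)C)(C(C)C)C(C)C)cc1OC | intermediate (not isolated)
8 | lithium [2,6-dimethoxy-4-(triisopropylsilyloxy)phenyl]triisopropoxyborate | [Li+].COc1cc(O[Si](C(C)C)(C(C)C)C(C)C)cc(OC)c1[B-](OC(C)C)(OC(C)C)OC(C)C | intermediate (not isolated)
9 | [2,6-dimethoxy-4-(triisopropylsilyloxy)phenyl]boronic acid | COc1cc(O[Si](C(C)C)(C(C)C)C(C)C)cc(OC)c1B(O)O | intermediate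
10 | 5,7-bis(benzyloxy)-8-[2,6-dimethoxy-4-(triisopropylsilyloxy)phenyl]-2-(4-methoxyphenyl)chromen-4-one | COc1ccc(-c2cc(=O)c3c(OCc4ccccc4)cc(OCc4ccccc4)c(-c4c(OC)cc(O[Si](C(C)C)(C(C)C)C(C)C)cc4OC)c3o2)cc1 | intermediate
11 | 5,7-bis(benzyloxy)-8-(4-hydroxy-2,6-dimethoxyphenyl)-2-(4-methoxyphenyl)chromen-4-one | COc1ccc(-c2cc(=O)c3c(OCc4ccccc4)cc(OCc4ccccc4)c(-c4c(OC)cc(O)cc4OC)c3o2)cc1 | intermediate
12 | 5,7-bis(benzyloxy)-8-(4-hydroxy-3-iodo-2,6-dimethoxyphenyl)-2-(4-methoxyphenyl)chromen-4-one (racemic axis) | COc1ccc(-c2cc(=O)c3c(OCc4ccccc4)cc(OCc4ccccc4)c(-c4c(OC)cc(O)c(I)c4OC)c3o2)cc1 | intermediate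
13 | carbon monoxide | [C-]#[O+] | starting material
14 | 1-(benzyloxy)-4-ethynylbenzene | C#Cc1ccc(OCc2ccccc2)cc1 | starting material
15 | 5,7-bis(benzyloxy)-8-{3-[3-(4-benzyloxyphenyl)prop-2-ynoyl]-4-hydroxy-2,6-dimethoxyphenyl}-2-(4-methoxyphenyl)chromen-4-one | COc1ccc(-c2cc(=O)c3c(OCc4ccccc4)cc(OCc4ccccc4)c(-c4c(OC)cc(O)c(C(=O)C#Cc5ccc(OCc6ccccc6)cc5)c4OC)c3o2)cc1 | intermediate (not isolated)
16 | 5,7-bis(benzyloxy)-8-{3-[3-(4-benzyloxyphenyl)-3-(diethylamino)prop-2-enoyl]-4-hydroxy-2,6-dimethoxyphenyl}-2-(4-methoxyphenyl)chromen-4-one (alkene geometry not defined) | COc1ccc(-c2cc(=O)c3c(OCc4ccccc4)cc(OCc4ccccc4)c(-c4c(OC)cc(O)c(C(=O)C=C(N(CC)CC)c5ccc(OCc6ccccc6)cc5)c4OC)c3o2)cc1 | intermediate (not isolated)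
17 | 5,7-bis(benzyloxy)-8-[2-(4-benzyloxyphenyl)-5,7-dimethoxy-4-oxochromen-6-yl]-2-(4-methoxyphenyl)chromen-4-one | COc1ccc(-c2cc(=O)c3c(OCc4ccccc4)cc(OCc4ccccc4)c(-c4c(OC)cc5oc(-c6ccc(OCc7ccccc7)cc6)cc(=O)c5c4OC)c3o2)cc1 | intermediate
18 | O5,O7,O5'',O4'''-tetrakis(dichloroboryl) derivative of 19 (formal representation of the boron aryloxides) | COc1ccc(-c2cc(=O)c3c(OB(Cl)Cl)cc(OB(Cl)Cl)c(-c4c(OC)cc5oc(-c6ccc(OB(Cl)Cl)cc6)cc(=O)c5c4OB(Cl)Cl)c3o2)cc1 | intermediate (not isolated)
19 | 5,7-dihydroxy-8-[5-hydroxy-2-(4-hydroxyphenyl)-7-methoxy-4-oxochromen-6-yl]-2-(4-methoxyphenyl)chromen-4-one | COc1ccc(-c2cc(=O)c3c(O)cc(O)c(-c4c(OC)cc5oc(-c6ccc(O)cc6)cc(=O)c5c4O)c3o2)cc1 | target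

Total step count: 9. Longest linear sequence: 7 steps (steps 1, 2, 5–9 from acacetin; equally steps 3, 4, 5–9 from 3,5-dimethoxyphenol).

Steps most likely to fail

Step 8.
- **Risk:** Oxidative addition at the electron-rich C–I bond flanked by OH and OMe may be sluggish under CO. Three processes could then take over: hydrodeiodination, interception of the aroylpalladium by diethylamine (aminocarbonylation), or direct alkynylation followed by 5-endo closure.
- **Fallback:** Ring C is assembled stepwise by chalcone chemistry, without CO or a competing amine.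
  - Setting out from 12, Stille coupling with tributyl(1-ethoxyvinyl)stannane [PdCl2(PPh3)2, dioxane, 100 °C] should give the 1-ethoxyvinyl arene F1.
  - Dilute HCl hydrolyses it to the 2-hydroxyacetophenone F2.
  - Claisen–Schmidt condensation with 4-(benzyloxy)benzaldehyde (KOH, EtOH/THF, rt, where the pyranone of half 1 is not opened) should give the (E)-2'-hydroxychalcone F3.
  - Catalytic I2 in DMSO at 120 °C effects the oxidative 6-endo cyclisation and comes back to the route at 17.

Step 5.
- **Risk:** Base-promoted protodeboronation of the electron-rich 2,6-dialkoxyarylboronic acid may outrun the slow transmetalation and reductive elimination at the tetra-ortho-substituted centre.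
- **Fallback:** An anhydrous, base-free Negishi coupling.
  - Setting out from 6, lithiation as in step 4 gives 7.
  - ZnCl2 in THF converts it into the arylzinc chloride F4.
  - This is coupled with 4 under Pd2(dba)3/RuPhos in THF at 65 °C, coming back to the route at 10.

Step 9.
- **Risk:** Cleavage of the unchelated benzyl ethers may be incomplete at temperatures where the methyl ethers are safe. On warming, methyl ether selectivity may erode or partly cleaved boron chelates may precipitate.
- **Fallback:** The two tasks are separated.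
  - Setting out from 17, hydrogenolysis (H2, 1 atm, Pd/C, THF/MeOH, rt) removes the three benzyl groups without any cationic species and should give the 5''-O-methyl triphenol F5.
  - AlCl3 in MeCN at 60 °C followed by dilute HCl then cleaves only the chelated peri methoxy group, arriving at 19.

Further compounds
F1 | step 8 | 5,7-bis(benzyloxy)-8-[3-(1-ethoxyvinyl)-4-hydroxy-2,6-dimethoxyphenyl]-2-(4-methoxyphenyl)chromen-4-one | COc1ccc(-c2cc(=O)c3c(OCc4ccccc4)cc(OCc4ccccc4)c(-c4c(OC)cc(O)c(C(=C)OCC)c4OC)c3o2)cc1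
F2 | step 8 | 8-(3-acetyl-4-hydroxy-2,6-dimethoxyphenyl)-5,7-bis(benzyloxy)-2-(4-methoxyphenyl)chromen-4-one | COc1ccc(-c2cc(=O)c3c(OCc4ccccc4)cc(OCc4ccccc4)c(-c4c(OC)cc(O)c(C(C)=O)c4OC)c3o2)cc1
F3 | step 8 | 5,7-bis(benzyloxy)-8-{3-[(E)-3-(4-benzyloxyphenyl)prop-2-enoyl]-4-hydroxy-2,6-dimethoxyphenyl}-2-(4-methoxyphenyl)chromen-4-one | COc1ccc(-c2cc(=O)c3c(OCc4ccccc4)cc(OCc4ccccc4)c(-c4c(OC)cc(O)c(C(=O)/C=C/c5ccc(OCc6ccccc6)cc5)c4OC)c3o2)cc1
F4 | step 5 | [2,6-dimethoxy-4-(triisopropylsilyloxy)phenyl]zinc chloride | Cl[Zn]c1c(OC)cc(O[Si](C(C)C)(C(C)C)C(C)C)cc1OC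
F5 | step 9 | 5,7-dihydroxy-8-[2-(4-hydroxyphenyl)-5,7-dimethoxy-4-oxochromen-6-yl]-2-(4-methoxyphenyl)chromen-4-one | COc1ccc(-c2cc(=O)c3c(O)cc(O)c(-c4c(OC)cc5oc(-c6ccc(O)cc6)cc(=O)c5c4OC)c3o2)cc1
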